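**Plan**

- Feature: ring A'' of the flavanone unit (C4a''–C5''–C6''–C7''–C8''–C8a'') is an acylphloroglucinol. C5''–C6''(OAr)–C7'' is a malonyl unit, and C4a''–C8a''–C8'' are the α-carbon, the oxygen-bearing carbon and the methyl carbon of a dihydropyranone whose ring oxygen O1'' already sits on C8a''.
- Retrosynthesis: remove two benzyl ethers and the 7''-O-methyl group; cut C7''–C8'' and C4a''–C5'' to an aryloxymalonyl dichloride and a silyl dienol ether; cut the C6''–O bond at the sp3 stage (flavone phenol + bromomalonate); cut the flavone through its chalcone; cut the diene at C8a''=C8'' (lactone methylenation) and at C2''–C3'' (vinylogous aldol).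
- Forward: the flavone heterocycle is closed first (chalcone, iodine/DMSO), then O-alkylation, saponification and chlorination give the dichloride. Separately, aldol, lactonization (the future flavanone heterocycle), O-silylation and methylenation give the diene. Ring A'' is closed last by the [3+3] double C-acylation, followed by 7''-O-methylation and hydrogenolysis.
- Stereochemistry: C2'' (S) is set once, in a Ti/BINOL-catalysed vinylogous Mukaiyama aldol, and is carried through without enolization at C3''.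

Key step: step 11

Assumption: the facial sense of the Ti/BINOL aldol is taken from simple aromatic aldehydes ((S)-BINOL, Si-face attack, (S)-carbinol); if the first batch shows the opposite sense, (R)-BINOL is used and nothing else changes.

Remark on the chemistry: silylative enolization of a β-alkoxy enone removes the α′-proton (this is how Danishefsky-type dienes are made). In a 6-methyl-2,3-dihydro-4H-pyran-4-one that proton is C3''–H, and the resulting 2H-pyran can ring-open and racemize C2''. The γ-silyl dienol ether of (S)-2-(4-benzyloxyphenyl)-6-methyl-2,3-dihydro-4H-pyran-4-one is therefore made by methylenation of a lactone, without any deprotonation.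

Remark on protecting groups: the flavone 5-OH and the 4'''-OH are both carried as benzyl ethers, so the last step is a neutral hydrogenolysis and no Lewis acid meets the flavanone.

**Route**

Step 1
Reactants: 1 2',6'-dihydroxy-4'-methoxyacetophenone
Product: 2 1-[2-(benzyloxy)-6-hydroxy-4-methoxyphenyl]ethan-1-one
Conditions: BnBr (1.05 equiv), K2CO3, acetone, reflux
Reagents that add atoms: benzyl bromide, BrCc1ccccc1
Why: Williamson etherification; after one benzylation the remaining ortho-hydroxyl stays hydrogen-bonded to the acetyl group and is much less nucleophilic, so the symmetric diol should stop at the mono-ether.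

Step 2
Reactants: 2 1-[2-(benzyloxy)-6-hydroxy-4-methoxyphenyl]ethan-1-one; 3 4-(tetrahydro-2H-pyran-2-yloxy)benzaldehyde
Product: 5 (E)-1-[2-(benzyloxy)-6-hydroxy-4-methoxyphenyl]-3-(4-hydroxyphenyl)prop-2-en-1-one, via THP-protected chalcone 4 (not isolated)
Conditions: KOH (50% aq.), EtOH, rt; then 2 M HCl, THF/EtOH, rt
Reagents that add atoms: none
Why: Claisen–Schmidt condensation of the methyl ketone with the non-enolizable aldehyde gives the (E)-enone; the THP acetal keeps the aldehyde from being deactivated as a phenoxide and is cleaved in the acidic quench.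

Step 3
Reactants: 5 (E)-1-[2-(benzyloxy)-6-hydroxy-4-methoxyphenyl]-3-(4-hydroxyphenyl)prop-2-en-1-one
Product: 6 5-(benzyloxy)-2-(4-hydroxyphenyl)-7-methoxy-4H-chromen-4-one
Conditions: I2 (10 mol %), DMSO, 120 °C
Reagents that add atoms: none
Why: iodine-catalysed oxidative cyclization of a 2'-hydroxychalcone (oxa-Michael addition, α-iodination, loss of HI, DMSO as terminal oxidant) is the standard flavone synthesis and tolerates free phenols; catalytic iodine and a short reaction time are chosen to spare the peri-benzyl ether.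

Step 4
Reactants: 6 5-(benzyloxy)-2-(4-hydroxyphenyl)-7-methoxy-4H-chromen-4-one; 7 dimethyl bromomalonate
Product: 8 dimethyl 2-{4-[5-(benzyloxy)-7-methoxy-4-oxo-4H-chromen-2-yl]phenoxy}malonate
Conditions: K2CO3, acetone, rt → 50 °C
Reagents that add atoms: none
Why: SN2 O-alkylation of the only free phenol by the bromomalonate makes the future C6''–O bond at an sp3 carbon, so no hindered aryl C–O coupling is needed.

Step 5
Reactants: 8 dimethyl 2-{4-[5-(benzyloxy)-7-methoxy-4-oxo-4H-chromen-2-yl]phenoxy}malonate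
Product: 9 2-{4-[5-(benzyloxy)-7-methoxy-4-oxo-4H-chromen-2-yl]phenoxy}malonic acid
Conditions: LiOH·H2O (2.5 equiv), THF/H2O, 0 °C → rt; then 1 M HCl, 0 °C
Reagents that add atoms: lithium hydroxide, [Li+].[OH-] (its oxygen becomes the OH oxygen of each carboxylic acid)
Why: ester saponification at or below room temperature; the flavone should survive cold dilute hydroxide, and the aryloxymalonic acid is kept cold to avoid decarboxylation.

Step 6
Reactants: 9 2-{4-[5-(benzyloxy)-7-methoxy-4-oxo-4H-chromen-2-yl]phenoxy}malonic acid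
Product: 10 2-{4-[5-(benzyloxy)-7-methoxy-4-oxo-4H-chromen-2-yl]phenoxy}malonyl dichloride
Conditions: 1-chloro-N,N,2-trimethylprop-1-en-1-amine (2.1 equiv), CH2Cl2, 0 °C → rt; evaporation, trituration with dry pentane, used at once
Reagents that add atoms: Ghosez's reagent (1-chloro-N,N,2-trimethylprop-1-en-1-amine), CC(C)=C(Cl)N(C)C
Why: the α-chloroenamine converts carboxylic acids into acid chlorides under neutral conditions without HCl, which should avoid both ketene formation at the acidic malonyl C–H and chloropyrylium formation at the basic flavone carbonyl.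

Step 7
Reactants: 11 4-(benzyloxy)benzaldehyde; 12 1-methoxy-1,3-bis(trimethylsilyloxy)buta-1,3-diene (Chan's diene)
Product: 14 methyl (S)-5-[4-(benzyloxy)phenyl]-5-hydroxy-3-oxopentanoate, via bis-silyl aldol adduct 13 (not isolated)
Conditions: Ti(OiPr)4/(S)-BINOL (10 mol %), 4 Å MS, THF, −78 °C → rt; then TFA, THF/H2O, −78 → 0 °C
Reagents that add atoms: none
Why: catalytic enantioselective vinylogous Mukaiyama aldol; the terminal CH2 of the diene adds to the Si face of the titanium-bound aldehyde, which sets C2'' as (S), and the acidic quench removes both silyl groups.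

Step 8
Reactants: 14 methyl (S)-5-[4-(benzyloxy)phenyl]-5-hydroxy-3-oxopentanoate
Product: 15 (S)-6-[4-(benzyloxy)phenyl]-4-hydroxy-5,6-dihydro-2H-pyran-2-one (enol form of the oxane-2,4-dione)
Conditions: K2CO3, MeOH, rt; then 1 M HCl to pH 2
Reagents that add atoms: none
Why: base-mediated lactonization of a δ-hydroxy-β-keto ester; the β-keto ester is held as its enolate, so retro-aldol and β-elimination at the carbinol should not compete, and the C–O bond at the stereocenter is not broken.

Step 9
Reactants: 15 (S)-6-[4-(benzyloxy)phenyl]-4-hydroxy-5,6-dihydro-2H-pyran-2-one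
Product: 16 (S)-6-[4-(benzyloxy)phenyl]-4-[(tert-butyldimethylsilyl)oxy]-5,6-dihydro-2H-pyran-2-one
Conditions: TBSCl, Et3N, CH2Cl2, 0 °C → rt; non-aqueous work-up
Reagents that add atoms: tert-butyldimethylsilyl chloride, CC(C)(C)[Si](C)(C)Cl
Why: O-silylation of the acidic cyclic 1,3-dicarbonyl enol gives the conjugated 4-silyloxy enoate, which places the silyl group on the future O4''.

Step 10
Reactants: 16 (S)-6-[4-(benzyloxy)phenyl]-4-[(tert-butyldimethylsilyl)oxy]-5,6-dihydro-2H-pyran-2-one
Product: 17 (S)-2-[4-(benzyloxy)phenyl]-4-[(tert-butyldimethylsilyl)oxy]-6-methylidene-3,6-dihydro-2H-pyran (the γ-silyl dienol ether of (S)-2-(4-benzyloxyphenyl)-6-methyl-2,3-dihydro-4H-pyran-4-one)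
Conditions: Cp2TiMe2 (2.5 equiv), toluene/THF, 65 °C, dark; filtration through basic alumina
Reagents that add atoms: dimethyltitanocene (Petasis reagent), [CH3-].[CH3-].[Ti+4].c1cc[cH-]c1.c1cc[cH-]c1
Why: Petasis methylenation of a lactone carbonyl to an exocyclic enol ether turns C8a''=O into C8a''=C8''H2 under neutral, non-basic conditions, so the 2-alkoxy-4-silyloxydiene should form as a single regioisomer with C2'' untouched.

Step 11
Reactants: 10 2-{4-[5-(benzyloxy)-7-methoxy-4-oxo-4H-chromen-2-yl]phenoxy}malonyl dichloride; 17 (S)-2-[4-(benzyloxy)phenyl]-4-[(tert-butyldimethylsilyl)oxy]-6-methylidene-3,6-dihydro-2H-pyran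
Product: 19 5-(benzyloxy)-2-{4-[((2S)-2-[4-(benzyloxy)phenyl]-5,7-dihydroxy-4-oxochroman-6-yl)oxy]phenyl}-7-methoxy-4H-chromen-4-one, via monoacylated pyranone acyl chloride 18 (not isolated)
Conditions: 10 (1.1 equiv), 2,6-di-tert-butyl-4-methylpyridine (2.2 equiv), CH2Cl2, −78 °C, slow addition of 17; → 0 °C; then 1 M HCl/THF, 0 °C
Reagents that add atoms: none
Why: Proposed new method: the exocyclic CH2 of 17, the terminus of a 2-alkoxy-4-silyloxy-1,3-diene, should attack one acyl chloride of 10 in an uncatalysed vinylogous Mukaiyama-type C-acylation (C7''–C8''), as 1,3-bis(silyloxy)dienes do with acid chlorides, with chloride removing the silyl group to give the 6-(acylmethyl)pyranone 18. In 18 the C8'' methylene lies between the new ketone and the vinylogous ester, so its dienol makes C4a'' nucleophilic, and a 6-(enolexo)-exo-trig C-acylation onto the second acyl chloride (or 6π-closure of the acylketene formed by loss of HCl) forms C4a''–C5''; the resulting cyclohexenetrione tautomerizes to aromatic ring A''. The closest known reaction types are the [3+3] α,α′-double C-acylation of enol ethers and silyl enol ethers by malonyl dichloride, [3+3] cyclizations of 1,3-bis(silyloxy)dienes with 1,3-dielectrophiles, and the Claisen cyclization of 3,5,7-triketo esters to acylphloroglucinols. No stereocenter is formed, and C2'' is preserved because the diene is regio-defined by its synthesis, C3''–H2 is never enolized and the hindered pyridine only traps HCl. The step needs C- over O-acylation and 6''/8'' regiocontrol: an O-cyclization of 18 would have to form a four- or eight-membered ring, O1'' is already bonded to C8a'' so the aryloxy carbon can only become C6'', and the symmetry of the malonyl unit makes the order of the two acylations immaterial. Slow addition of 17 to a slight excess of 10 should suppress the 2:1 adduct and protodesilylation of the diene.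

Step 12
Reactants: 19 5-(benzyloxy)-2-{4-[((2S)-2-[4-(benzyloxy)phenyl]-5,7-dihydroxy-4-oxochroman-6-yl)oxy]phenyl}-7-methoxy-4H-chromen-4-one
Product: 20 5-(benzyloxy)-2-{4-[((2S)-2-[4-(benzyloxy)phenyl]-5-hydroxy-7-methoxy-4-oxochroman-6-yl)oxy]phenyl}-7-methoxy-4H-chromen-4-one
Conditions: CH2N2 (1.5 equiv), Et2O/MeOH, 0 °C
Reagents that add atoms: diazomethane, C=[N+]=[N-]
Why: diazomethane O-methylates the acidic, unchelated 7''-phenol (para to the C4'' carbonyl) while the 5''-hydroxyl is held in a hydrogen bond to C4''=O; no base is present, so the flavanone cannot open to a chalcone and racemize.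

Step 13
Reactants: 20 5-(benzyloxy)-2-{4-[((2S)-2-[4-(benzyloxy)phenyl]-5-hydroxy-7-methoxy-4-oxochroman-6-yl)oxy]phenyl}-7-methoxy-4H-chromen-4-one
Product: 21 5-hydroxy-2-{4-[((2S)-5-hydroxy-2-(4-hydroxyphenyl)-7-methoxy-4-oxochroman-6-yl)oxy]phenyl}-7-methoxy-4H-chromen-4-one (CNP0202121.1)
Conditions: H2 (1 atm), 10% Pd/C, THF/EtOAc, rt
Reagents that add atoms: none
Why: hydrogenolysis of the two benzyl aryl ethers over Pd/C is neutral and should leave the methyl ethers, the diaryl ether, the flavone C2=C3 bond and the C2'' stereocenter intact when stopped after two equivalents of hydrogen.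

**Compound list**

1 | 2',6'-dihydroxy-4'-methoxyacetophenone | CC(=O)c1c(O)cc(OC)cc1O | starting material
2 | 1-[2-(benzyloxy)-6-hydroxy-4-methoxyphenyl]ethan-1-one | CC(=O)c1c(O)cc(OC)cc1OCc1ccccc1 | intermediate
3 | 4-(tetrahydro-2H-pyran-2-yloxy)benzaldehyde | O=Cc1ccc(OC2CCCCO2)cc1 | starting material
4 | (E)-1-[2-(benzyloxy)-6-hydroxy-4-methoxyphenyl]-3-[4-(tetrahydro-2H-pyran-2-yloxy)phenyl]prop-2-en-1-one (not isolated) | COc1cc(O)c(C(=O)/C=C/c2ccc(OC3CCCCO3)cc2)c(OCc2ccccc2)c1 | intermediate
5 | (E)-1-[2-(benzyloxy)-6-hydroxy-4-methoxyphenyl]-3-(4-hydroxyphenyl)prop-2-en-1-one | COc1cc(O)c(C(=O)/C=C/c2ccc(O)cc2)c(OCc2ccccc2)c1 | intermediate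
6 | 5-(benzyloxy)-2-(4-hydroxyphenyl)-7-methoxy-4H-chromen-4-one | COc1cc(OCc2ccccc2)c2c(=O)cc(-c3ccc(O)cc3)oc2c1 | intermediate
7 | dimethyl bromomalonate | COC(=O)C(Br)C(=O)OC | starting material
8 | dimethyl 2-{4-[5-(benzyloxy)-7-methoxy-4-oxo-4H-chromen-2-yl]phenoxy}malonate | COC(=O)C(Oc1ccc(cc1)-c1cc(=O)c2c(OCc3ccccc3)cc(OC)cc2o1)C(=O)OC | intermediate
9 | 2-{4-[5-(benzyloxy)-7-methoxy-4-oxo-4H-chromen-2-yl]phenoxy}malonic acid | OC(=O)C(Oc1ccc(cc1)-c1cc(=O)c2c(OCc3ccccc3)cc(OC)cc2o1)C(=O)O | intermediate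
10 | 2-{4-[5-(benzyloxy)-7-methoxy-4-oxo-4H-chromen-2-yl]phenoxy}malonyl dichloride | O=C(Cl)C(Oc1ccc(cc1)-c1cc(=O)c2c(OCc3ccccc3)cc(OC)cc2o1)C(Cl)=O | intermediate
11 | 4-(benzyloxy)benzaldehyde | O=Cc1ccc(OCc2ccccc2)cc1 | starting material
12 | 1-methoxy-1,3-bis(trimethylsilyloxy)buta-1,3-diene (Chan's diene) | COC(O[Si](C)(C)C)=CC(=C)O[Si](C)(C)C | starting material
13 | methyl (S)-5-[4-(benzyloxy)phenyl]-3,5-bis(trimethylsilyloxy)pent-2-enoate (not isolated) | COC(=O)C=C(O[Si](C)(C)C)C[C@H](O[Si](C)(C)C)c1ccc(OCc2ccccc2)cc1 | intermediate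
14 | methyl (S)-5-[4-(benzyloxy)phenyl]-5-hydroxy-3-oxopentanoate | COC(=O)CC(=O)C[C@H](O)c1ccc(OCc2ccccc2)cc1 | intermediate
15 | (S)-6-[4-(benzyloxy)phenyl]-4-hydroxy-5,6-dihydro-2H-pyran-2-one | O=C1C=C(O)C[C@@H](c2ccc(OCc3ccccc3)cc2)O1 | intermediate
16 | (S)-6-[4-(benzyloxy)phenyl]-4-[(tert-butyldimethylsilyl)oxy]-5,6-dihydro-2H-pyran-2-one | O=C1C=C(O[Si](C)(C)C(C)(C)C)C[C@@H](c2ccc(OCc3ccccc3)cc2)O1 | intermediate
17 | (S)-2-[4-(benzyloxy)phenyl]-4-[(tert-butyldimethylsilyl)oxy]-6-methylidene-3,6-dihydro-2H-pyran | C=C1C=C(O[Si](C)(C)C(C)(C)C)C[C@@H](c2ccc(OCc3ccccc3)cc2)O1 | intermediate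
18 | 4-[(S)-2-(4-benzyloxyphenyl)-4-oxo-3,4-dihydro-2H-pyran-6-yl]-2-{4-[5-(benzyloxy)-7-methoxy-4-oxo-4H-chromen-2-yl]phenoxy}-3-oxobutanoyl chloride (not isolated) | O=C1C[C@@H](c2ccc(OCc3ccccc3)cc2)OC(CC(=O)C(Oc2ccc(cc2)-c2cc(=O)c3c(OCc4ccccc4)cc(OC)cc3o2)C(Cl)=O)=C1 | intermediate
19 | 5-(benzyloxy)-2-{4-[((2S)-2-[4-(benzyloxy)phenyl]-5,7-dihydroxy-4-oxochroman-6-yl)oxy]phenyl}-7-methoxy-4H-chromen-4-one | COc1cc(OCc2ccccc2)c2c(=O)cc(-c3ccc(Oc4c(O)cc5c(c4O)C(=O)C[C@@H](c4ccc(OCc6ccccc6)cc4)O5)cc3)oc2c1 | intermediate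
20 | 5-(benzyloxy)-2-{4-[((2S)-2-[4-(benzyloxy)phenyl]-5-hydroxy-7-methoxy-4-oxochroman-6-yl)oxy]phenyl}-7-methoxy-4H-chromen-4-one | COc1cc(OCc2ccccc2)c2c(=O)cc(-c3ccc(Oc4c(OC)cc5c(c4O)C(=O)C[C@@H](c4ccc(OCc6ccccc6)cc4)O5)cc3)oc2c1 | intermediate
21 | 5-hydroxy-2-{4-[((2S)-5-hydroxy-2-(4-hydroxyphenyl)-7-methoxy-4-oxochroman-6-yl)oxy]phenyl}-7-methoxy-4H-chromen-4-one | COc1cc(O)c2c(=O)cc(-c3ccc(Oc4c(OC)cc5c(c4O)C(=O)C[C@@H](c4ccc(O)cc4)O5)cc3)oc2c1 | target

**Step count**

Total steps: 13. Longest linear sequence: 9 steps (steps 1–6, then 11–13); the diene branch is steps 7–10.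

**Steps most likely to fail, with fallbacks**

Step 11 (Proposed new method). The bimolecular first acylation may be outrun by protodesilylation of the diene or by oligomerization (one dichloride bridging two dienes), and the mono-acylated intermediate may lose HCl to a ketene that dimerizes instead of closing. The fallback uses known reactions only: ring A'' is taken ready-made and the diaryl ether is formed by cross-coupling. It sets out from 6 and 11 and rejoins the route at 21. Phenol 6 is converted with Tf2O/pyridine into 4-[5-(benzyloxy)-7-methoxy-4-oxo-4H-chromen-2-yl]phenyl triflate F1. Elbs persulfate oxidation of commercial 2'-hydroxy-4',6'-dimethoxyacetophenone gives 2',5'-dihydroxy-4',6'-dimethoxyacetophenone F2. Its only non-chelated hydroxyl is coupled with F1 by a Pd-catalysed (Buchwald–Hartwig-type) diaryl ether synthesis (bulky biarylphosphine, K3PO4, toluene, 100 °C) to give diaryl ether ketone F3. Claisen–Schmidt condensation of F3 with aldehyde 11 gives chalcone F4, and NaOAc in refluxing EtOH closes it through its single free ortho-hydroxyl to the racemic 5''-O-methyl flavanone F5, so no 6''/8'' ambiguity arises. BCl3/pentamethylbenzene then removes the peri-methyl group and both benzyl groups to give the racemic target F6, and preparative chiral HPLC delivers 21.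

Step 10. The electron-rich vinylogous carbonyl may be methylenated only slowly, silicon may be lost hydrolytically from 16, and 17 may isomerize or hydrolyse under traces of acid during isolation. The fallback activates the future C8'' with an ester instead of pre-forming the diene; it sets out from 15 and rejoins at 19. O-Methylation of 15 (Me2SO4, K2CO3, acetone) gives the robust (S)-6-[4-(benzyloxy)phenyl]-4-methoxy-5,6-dihydro-2H-pyran-2-one F7. The non-basic Reformatsky reagent from tert-butyl bromoacetate adds to its lactone carbonyl, and dilute acid converts the hemiketal, with loss of methanol, into tert-butyl 2-[(S)-2-(4-benzyloxyphenyl)-4-oxo-3,4-dihydro-2H-pyran-6-yl]acetate F8 (1,2-addition and transposition of a vinylogous ester). The side-chain CH2 of F8 is estimated to be about ten pKa units more acidic than C3''–H2, so TBSOTf/Et3N at −78 °C should enolize it selectively, and the [3+3] with 10 gives the 8''-tert-butoxycarbonyl analogue of 19, F9. TFA cleaves the ester, and the resulting 2,4,6-trioxygenated benzoic acid, the 8''-carboxylic acid F10, decarboxylates on gentle warming to 19.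

Step 6. The malonic acid may decarboxylate on activation, or the dichloride may lose HCl to a chlorocarbonyl ketene that dimerizes before use. The fallback changes the acyl leaving group and the mode of C-acylation; it sets out from 9 and rejoins at 19. Cyanuric fluoride/pyridine converts 9 into 2-{4-[5-(benzyloxy)-7-methoxy-4-oxo-4H-chromen-2-yl]phenoxy}malonyl difluoride F11, which is far less prone to ketene formation and can be purified. With diene 17 and a catalytic anhydrous fluoride source (TASF), Si–F bond formation should drive both C-acylations.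

**Further compounds**

F1 | step 11 | 4-[5-(benzyloxy)-7-methoxy-4-oxo-4H-chromen-2-yl]phenyl trifluoromethanesulfonate | COc1cc(OCc2ccccc2)c2c(=O)cc(-c3ccc(OS(=O)(=O)C(F)(F)F)cc3)oc2c1
F2 | step 11 | 1-(2,5-dihydroxy-4,6-dimethoxyphenyl)ethan-1-one | CC(=O)c1c(O)cc(OC)c(O)c1OC
F3 | step 11 | 1-(5-{4-[5-(benzyloxy)-7-methoxy-4-oxo-4H-chromen-2-yl]phenoxy}-2-hydroxy-4,6-dimethoxyphenyl)ethan-1-one | CC(=O)c1c(O)cc(OC)c(Oc2ccc(cc2)-c2cc(=O)c3c(OCc4ccccc4)cc(OC)cc3o2)c1OC
F4 | step 11 | (E)-3-[4-(benzyloxy)phenyl]-1-(5-{4-[5-(benzyloxy)-7-methoxy-4-oxo-4H-chromen-2-yl]phenoxy}-2-hydroxy-4,6-dimethoxyphenyl)prop-2-en-1-one | O=C(/C=C/c1ccc(OCc2ccccc2)cc1)c1c(O)cc(OC)c(Oc2ccc(cc2)-c2cc(=O)c3c(OCc4ccccc4)cc(OC)cc3o2)c1OC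
F5 | step 11 | racemic 5-(benzyloxy)-2-{4-[(2-[4-(benzyloxy)phenyl]-5,7-dimethoxy-4-oxochroman-6-yl)oxy]phenyl}-7-methoxy-4H-chromen-4-one | COc1cc2OC(c3ccc(OCc4ccccc4)cc3)CC(=O)c2c(OC)c1Oc1ccc(cc1)-c1cc(=O)c2c(OCc3ccccc3)cc(OC)cc2o1
F6 | step 11 | racemic 5-hydroxy-2-{4-[(5-hydroxy-2-(4-hydroxyphenyl)-7-methoxy-4-oxochroman-6-yl)oxy]phenyl}-7-methoxy-4H-chromen-4-one | COc1cc(O)c2c(=O)cc(-c3ccc(Oc4c(OC)cc5c(c4O)C(=O)CC(c4ccc(O)cc4)O5)cc3)oc2c1
F7 | step 10 | (S)-6-[4-(benzyloxy)phenyl]-4-methoxy-5,6-dihydro-2H-pyran-2-one | O=C1C=C(OC)C[C@@H](c2ccc(OCc3ccccc3)cc2)O1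
F8 | step 10 | tert-butyl 2-[(S)-2-(4-benzyloxyphenyl)-4-oxo-3,4-dihydro-2H-pyran-6-yl]acetate | O=C1C[C@@H](c2ccc(OCc3ccccc3)cc2)OC(CC(=O)OC(C)(C)C)=C1
F9 | step 10 | tert-butyl (2S)-2-[4-(benzyloxy)phenyl]-6-{4-[5-(benzyloxy)-7-methoxy-4-oxo-4H-chromen-2-yl]phenoxy}-5,7-dihydroxy-4-oxochromane-8-carboxylate | COc1cc(OCc2ccccc2)c2c(=O)cc(-c3ccc(Oc4c(O)c(C(=O)OC(C)(C)C)c5c(c4O)C(=O)C[C@@H](c4ccc(OCc6ccccc6)cc4)O5)cc3)oc2c1
F10 | step 10 | (2S)-2-[4-(benzyloxy)phenyl]-6-{4-[5-(benzyloxy)-7-methoxy-4-oxo-4H-chromen-2-yl]phenoxy}-5,7-dihydroxy-4-oxochromane-8-carboxylic acid | COc1cc(OCc2ccccc2)c2c(=O)cc(-c3ccc(Oc4c(O)c(C(=O)O)c5c(c4O)C(=O)C[C@@H](c4ccc(OCc6ccccc6)cc4)O5)cc3)oc2c1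
F11 | step 6 | 2-{4-[5-(benzyloxy)-7-methoxy-4-oxo-4H-chromen-2-yl]phenoxy}malonyl difluoride | O=C(F)C(Oc1ccc(cc1)-c1cc(=O)c2c(OCc3ccccc3)cc(OC)cc2o1)C(F)=O
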